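The alder run ends lower than it stood at 1.8 h, 0.3656 M against 0.4449 M, so in that flask target is lost as well as made. The larch run is reckoned here as two lags in series, one making target and one draining it.

| flask | starting material | reagent | time |
|---|---|---|---|
| cedar | 0.500 M | 0.550 M |  |
| alder | 1.50 M | 0.550 M |  |
| birch | 0.500 M | 0.280 M |  |
| larch | 0.170 M | 1.70 M | 4.4 h |

- cedar run (time / h: [target] / M): 0.18: 0.0081; 0.28: 0.0150; 0.44: 0.0190; 0.70: 0.0386; 1.1: 0.0671; 1.8: 0.1233; 2.8: 0.2008; 4.4: 0.2514
- alder run (time / h: [target] / M): 0.18: 0.0270; 0.28: 0.0519; 0.44: 0.0961; 0.70: 0.1985; 1.1: 0.3492; 1.8: 0.4449; 2.8: 0.4323; 4.4: 0.3656
- birch run (time / h: [target] / M): 0.18: 0.0019; 0.28: 0.0073; 0.44: 0.0057; 0.70: 0.0072; 1.1: 0.0122; 1.8: 0.0240; 2.8: 0.0469; 4.4: 0.0790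

(scatter of a reading: 0.002 M)

* apparent order in [reagent] of the starting rate, round the charge of the cedar run (the rate where two percent of its starting material have turned into target)
* apparent order in [starting material] of the starting rate, round the charge of the cedar run (the rate where two percent of its starting material have turned into target) (one fixed amount of target, the same in the runs compared)
* target in the larch run at 4.4 h, as a share of the starting material charged

- Overall: starting material + reagent -> target.
- Constant volume, constant temperature.
- "The second partner" is reagent.
- An order is taken over about fifteen percent of the charge, up and down.

The first readings give the making lag. With 3.00 times the starting material, the alder run reads 3.33 times the cedar run. With half the reagent, the birch run reads 0.235 of it. These ratios are rough, for the birch reading of 0.0019 M is of the size of the scatter, 0.002 M; as readings they point to first order in starting material and second order in reagent, with orders near 1.10 and 2.15. In the larch run, reagent can fall by 10.0% of its charge at most, so it is treated as constant (pseudo-first-order). The first cedar reading over its time, scaled to the larch reagent by the square, then gives the fall of c_starting material in the larch run an estimated constant of 0.860 /h, a time constant of 1.16 h.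

The drain comes from a balance on the alder run, where reagent is the limiting reagent, 0.550 M against 1.50 M of starting material. One reagent goes into each target. Suppose the whole reagent charge has been converted by 4.4 h. Then the balance puts the target lost at 0.184 M. Taken as first order, the loss removes its constant times c_target per hour, so the amount lost equals that constant times the area under the curve, which the readings put at 91.3 M·min. This gives the loss constant, the fraction of target lost per hour, as 0.121 /h, a time constant of 8.25 h, longer than the making lag.

By 4.4 h the making lag has turned nearly all of the larch starting material, so the loss is the correction to compute. The two lags give a share of 65.6%. The forecast gives 70%, higher than this reckoning, with orders 1.9 in reagent and 1 in starting material: “Target then decays for about 3.5 h, leaving roughly 70%.”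

The larch flask gives 64.5%, with orders 1.8 in reagent and 1.0 in starting material.

    starting material + 2 reagent → target + reagent (0.2639 /M²/h)
    target → decomposed product (0.1235 /h)
    starting material + reagent + target → 2 target (4.464 /M²/h)

The step in which target helps to make itself makes no difference to the larch value. At the loss constant 0.121 /h, a share of 64.5% corresponds to 3.62 h of exposure out of 4.4 h. Over the alder tail from 2.8 h to 4.4 h, the same constant leaves 0.356 M of the 0.4323 M read, and the reading stands at 0.3656 M, higher by 0.00960 M.

The runs are calculated with made-up constants; the scatter is artificial.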